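Ring B is opened at C6–C7. Its C6 carbinol, C7 methylene and C8 oxygen are read as the β-hydroxy ketone C6(OH)–C7H2–C8(=O), which a Ferrier carbocyclisation delivers in one operation from a fused oxane that has an oxygen where ring B has C7. Hydration of an exocyclic enol ether unmasks a C6 aldehyde and a C7 nucleophile, which close the carbocycle and set C6. The precursor is a cis-fused 1-methoxy-3-methylene-isochromane on ring A that carries C9 with its ketal-masked side chain. Its C9/C10 centres come from an enantioselective Ireland–Claisen rearrangement. Its cis fusion comes from an iodolactone-derived spiro-epoxide that is isomerised to the C6 aldehyde, because direct hydroboration of the exocyclic methylene is expected to give the trans series.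

Key step: step 10

Atom labels follow labdane numbering: ring A is C1–C5 and C10, ring B is C5–C10, and the side chain C11–C16 sits on C9.

Assumption: the sense of induction of the (4S,5S)-diazaborolidine bromide in the Claisen step is taken by analogy with simple allylic esters; if a model run gives the antipodal acid, the (4R,5R)-reagent is used and nothing else changes.

Step 1
Reactants: 1 β-cyclocitral
Product: 2 β-cyclogeraniol
Conditions: NaBH4, MeOH, 0 °C
Reagents that add atoms: none
Why: Hydride 1,2-reduction of the conjugated aldehyde (NaBH4 reduction) gives the allylic alcohol and creates no stereocentre.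

Step 2
Reactants: 3 5-oxohexanoic acid
Product: 5 ketal acid [4-(2-methyl-1,3-dioxolan-2-yl)butanoic acid], via hydroxyethyl ester ketal 4 (not isolated)
Conditions: HOCH2CH2OH (3 equiv), TsOH·H2O (cat.), toluene, reflux with azeotropic removal of water; then NaOH, MeOH/H2O, 23 °C; 1 M HCl to pH 4 at 0 °C
Reagents that add atoms: ethylene glycol, OCCO
Why: Acid-catalysed ketalisation protects the ketone while the glycol also esterifies the carboxyl, and saponification of that ester returns the acid without touching the base-stable dioxolane.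

Step 3
Reactants: 2 β-cyclogeraniol; 5 ketal acid
Product: 6 β-cyclogeranyl 4-(2-methyl-1,3-dioxolan-2-yl)butanoate
Conditions: DCC, DMAP (cat.), CH2Cl2, 0 → 23 °C
Reagents that add atoms: none
Why: Steglich esterification couples the hindered allylic alcohol under neutral conditions that spare the dioxolane and the ionisable allylic C–O bond.

Step 4
Reactants: 6 β-cyclogeranyl ester
Product: 8 Claisen acid [(2S)-4-(2-methyl-1,3-dioxolan-2-yl)-2-((1S)-1,3,3-trimethyl-2-methylidenecyclohexyl)butanoic acid], via boron ketene acetal 7 (not isolated)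
Conditions: (4S,5S)-2-bromo-4,5-diphenyl-1,3-bis{[3,5-bis(trifluoromethyl)phenyl]sulfonyl}-1,3,2-diazaborolidine (1.2 equiv), i-Pr2NEt (1.5 equiv), CH2Cl2, −78 °C; then 4 → 23 °C; pH 5 buffer
Reagents that add atoms: none
Why: Enantioselective Ireland–Claisen rearrangement, in which soft enolisation in CH2Cl2 with the hindered amine gives the boron ketene acetal with C11 cis to O–B, and its [3,3] shift through a chair (ring methyl pseudo-axial, C11 equatorial) forms C9–C10 with the like (S,S) relationship that the target needs, while the chiral boron ligand selects the enolate face.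

Step 5
Reactants: 8 Claisen acid
Product: 9 iodolactone [cis-fused γ-lactone with C5–O and C6H2I]
Conditions: I2 (1.5 equiv), NaHCO3 (3 equiv), MeCN/H2O, 0 °C, dark
Reagents that add atoms: iodine, II
Why: Iodolactonisation (5-exo, attack at the tertiary C5) can only give the cis-fused γ-lactone, so the C5–O bond is fixed cis to C9 whatever the conformation of ring A.

Step 6
Reactants: 9 iodolactone
Product: 10 epoxy benzyl ester [spiro-epoxide at C5/C6]
Conditions: BnOH (5 equiv), K2CO3 (2 equiv), THF, 40 °C
Reagents that add atoms: benzyl alcohol, OCc1ccccc1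
Why: Lactone alcoholysis by benzyloxide frees the C5 alkoxide, which closes onto the iodomethyl carbon (intramolecular Williamson displacement) to give the spiro-epoxide with retention at C5 and the benzyl ester in one operation.

Step 7
Reactants: 10 epoxy benzyl ester
Product: 11 aldehyde benzyl ester [C6 aldehyde cis to C9]
Conditions: BF3·OEt2 (0.3 equiv), CH2Cl2, −78 °C; Et3N quench
Reagents that add atoms: none
Why: Meinwald rearrangement, in which BF3 ionises the tertiary C5–O bond and a hydride moves from C6 to C5 on the face opposite the departing oxygen (the boron-bound oxygen stays on the open face while the small hydride passes between the two axial methyls), so that C6 ends cis to C9 and the new H-5 cis to the C10 methyl, which is the cis ring fusion.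

Step 8
Reactants: 11 aldehyde benzyl ester
Product: 13 methyl pseudo-ester [1-methoxy-isochroman-3-one], via aldehydo acid 12 (not isolated)
Conditions: H2 (1 atm), 10% Pd/C, EtOAc, 23 °C; filter; then MeOH (10 equiv), PPTS (0.1 equiv), 4 Å MS, CH2Cl2, 23 °C
Reagents that add atoms: methanol, CO
Why: Hydrogenolysis frees the C8 carboxyl without reducing the hindered aldehyde, the aldehydo acid closes to its six-membered pseudo-acid, and PPTS-catalysed exchange with a limited amount of methanol (Fischer-type acetalisation) gives the methyl acyloxy acetal while the hindered carboxyl is not esterified and the dioxolane is not exchanged, both anomers being carried on.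

Step 9
Reactants: 13 methyl pseudo-ester
Product: 14 1-methoxy-3-methylene-isochromane [the oxane precursor]
Conditions: Cp2TiMe2 (3 equiv), toluene, 70 °C, dark; filtration through basic alumina
Reagents that add atoms: dimethyltitanocene, [CH3-].[CH3-].[Ti+4].c1cc[cH-]c1.c1cc[cH-]c1
Why: Petasis methylenation, in which the titanium methylidene formed on heating converts the lactone carbonyl into the exocyclic enol ether by [2+2] addition and cycloreversion without acid or base, so that C9, the acetal and the dioxolane stay intact.

Step 10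
Reactants: 14 1-methoxy-3-methylene-isochromane
Product: 16 cis-decalin hydroxy ketone [C6–OH and C8=O], via mercurio keto aldehyde 15 (not isolated)
Conditions: Hg(OCOCF3)2 (5 mol%), acetone/H2O (4:1), 0 → 23 °C
Reagents that add atoms: water, O
Why: Divalent mercury adds to the exocyclic enol ether of 14 with water at C8, the hemiketal opens at the ring O–C8 bond, C6 loses methanol, and the C6 aldehyde then faces the C7-mercurated C8 ketone 15, whose C7 adds to C6 in an aldol step that releases the mercury salt for the next turnover. The closest known reaction type is the Ferrier carbocyclisation of 6-deoxyhex-5-enopyranosides to 3-hydroxycyclohexanones, and 14 is such a 2-alkoxy-6-methylene-oxane, only deoxygenated and fused to ring A. Ring B closes in the 6-(enolendo)-exo-trig mode, because the C7=C8 enol bond lies inside the ring that forms. The one new stereocentre, C6, is set in a chair transition state on the cis-fused scaffold in which the aldehyde oxygen takes the equatorial site, the axial site being blocked by the axial C1 methylene of ring A, and this places the hydroxyl cis to H-5 and to the C10 methyl. The step needs C7 and not C9 to become the nucleophile, which the position of the enol ether secures by putting mercury on C7, and it needs C9, C5 and the dioxolane to survive, which the near-neutral medium, the low loading of the mercury salt and the absence of a free enolate secure.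

Step 11
Reactants: 16 cis-decalin hydroxy ketone
Product: 17 diol [C6–OH and C8(CH3)–OH]
Conditions: CeCl3 (dried, 4 equiv), MeLi (4 equiv), THF, −78 °C
Reagents that add atoms: methyllithium, [Li]C
Why: Organocerium 1,2-addition avoids enolisation toward C9, and in the cis-decalin chair with C11 axial the lower face of C8 is shielded by the axial C1 methylene of ring A, so methyl enters equatorially from the face of the C6 alkoxide and the new hydroxyl is axial, trans to C11 and to the C10 methyl.

Step 12
Reactants: 17 diol
Product: 18 C6 monoacetate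
Conditions: Ac2O (2 equiv), pyridine, DMAP (cat.), CH2Cl2, 0 → 23 °C
Reagents that add atoms: acetic anhydride, CC(=O)OC(C)=O
Why: Acylation takes the secondary equatorial C6 hydroxyl selectively, the tertiary axial C8 hydroxyl being unreactive under these conditions.

Step 13
Reactants: 18 C6 monoacetate
Product: 19 hydroxy methyl ketone [C13 ketone free]
Conditions: PPTS (0.2 equiv), acetone/H2O (9:1), 45 °C
Reagents that add atoms: water, O
Why: Mild acid-catalysed ketal hydrolysis unmasks the C13 methyl ketone without cleaving the acetate or dehydrating the tertiary alcohol.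

Step 14
Reactants: 19 hydroxy methyl ketone; 20 allyl diethylphosphonoacetate
Product: 21 allyl (E)-enoate
Conditions: 20 (2.0 equiv), NaH (1.9 equiv), THF, 0 → 45 °C
Reagents that add atoms: none
Why: Horner–Wadsworth–Emmons olefination of the methyl ketone with the sodium salt of 20, kept in slight excess over NaH so that no free base remains for the acetate or the tertiary alcohol, should favour the (E)-trisubstituted enoate with the C12 chain trans to the ester, and any (Z)-isomer is removed by chromatography.

Step 15
Reactants: 21 allyl (E)-enoate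
Product: 22 CNP0221670.1
Conditions: Pd(PPh3)4 (5 mol%), morpholine (5 equiv), THF, 23 °C; pH 4 work-up
Reagents that add atoms: none
Why: Tsuji–Trost deallylation, in which zerovalent palladium ionises the allyl ester and morpholine traps the allyl fragment, releases the acid without touching the acetate, the tertiary alcohol or the (E)-alkene.

Compound list

1 | β-cyclocitral (2,6,6-trimethylcyclohex-1-ene-1-carbaldehyde) | CC1=C(C=O)C(C)(C)CCC1 | starting material
2 | β-cyclogeraniol [(2,6,6-trimethylcyclohex-1-en-1-yl)methanol] | CC1=C(CO)C(C)(C)CCC1 | intermediate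
3 | 5-oxohexanoic acid | CC(=O)CCCC(=O)O | starting material
4 | 2-hydroxyethyl 4-(2-methyl-1,3-dioxolan-2-yl)butanoate | CC1(CCCC(=O)OCCO)OCCO1 | intermediate (not isolated)
5 | 4-(2-methyl-1,3-dioxolan-2-yl)butanoic acid | CC1(CCCC(=O)O)OCCO1 | intermediate
6 | (2,6,6-trimethylcyclohex-1-en-1-yl)methyl 4-(2-methyl-1,3-dioxolan-2-yl)butanoate | CC1=C(COC(=O)CCCC2(C)OCCO2)C(C)(C)CCC1 | intermediate
7 | boron ketene acetal of 6: C8 carries the β-cyclogeranyloxy group and the O-[(4S,5S)-4,5-diphenyl-1,3-bis(3,5-bis(trifluoromethyl)phenylsulfonyl)-1,3,2-diazaborolidin-2-yl] group, C11 cis to O–B | CC1=C(CO/C(OB2N([C@@H](c3ccccc3)[C@H](c4ccccc4)N2S(=O)(=O)c5cc(cc(c5)C(F)(F)F)C(F)(F)F)S(=O)(=O)c6cc(cc(c6)C(F)(F)F)C(F)(F)F)=C/CCC7(C)OCCO7)C(C)(C)CCC1 | intermediate (not isolated)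
8 | (2S)-4-(2-methyl-1,3-dioxolan-2-yl)-2-[(1S)-1,3,3-trimethyl-2-methylidenecyclohexyl]butanoic acid | OC(=O)[C@@H](CCC1(C)OCCO1)[C@]2(C)CCCC(C)(C)C2=C | intermediate
9 | (3S,3aS,7aS)-7a-(iodomethyl)-3a,7,7-trimethyl-3-[2-(2-methyl-1,3-dioxolan-2-yl)ethyl]hexahydro-1-benzofuran-2(3H)-one | O=C1[C@@H](CCC3(C)OCCO3)[C@]2(C)CCCC(C)(C)[C@]2(CI)O1 | intermediate
10 | benzyl (2S)-4-(2-methyl-1,3-dioxolan-2-yl)-2-[(3S,4S)-4,8,8-trimethyl-1-oxaspiro[2.5]octan-4-yl]butanoate | O=C(OCc1ccccc1)[C@@H](CCC4(C)OCCO4)[C@]2(C)CCCC(C)(C)[C@]23OC3 | intermediate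
11 | benzyl (2S)-2-[(1R,2S)-2-formyl-1,3,3-trimethylcyclohexyl]-4-(2-methyl-1,3-dioxolan-2-yl)butanoate | O=C(OCc1ccccc1)[C@@H](CCC3(C)OCCO3)[C@]2(C)CCCC(C)(C)[C@@H]2C=O | intermediate
12 | (2S)-2-[(1R,2S)-2-formyl-1,3,3-trimethylcyclohexyl]-4-(2-methyl-1,3-dioxolan-2-yl)butanoic acid (equilibrating with its cyclic pseudo-acid) | OC(=O)[C@@H](CCC3(C)OCCO3)[C@]2(C)CCCC(C)(C)[C@@H]2C=O | intermediate (not isolated)
13 | (1R,4S,4aR,8aS)-1-methoxy-4a,8,8-trimethyl-4-[2-(2-methyl-1,3-dioxolan-2-yl)ethyl]hexahydro-1H-isochromen-3(4H)-one (cis-fused; the 1R anomer is drawn, the C1 epimer is equally usable) | CO[C@@H]1OC(=O)[C@@H](CCC3(C)OCCO3)[C@]2(C)CCCC(C)(C)[C@H]12 | intermediate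
14 | (1R,4S,4aS,8aS)-1-methoxy-4a,8,8-trimethyl-3-methylidene-4-[2-(2-methyl-1,3-dioxolan-2-yl)ethyl]octahydro-1H-isochromene (cis-fused; the 1R anomer is drawn, the C1 epimer is equally usable) | CO[C@@H]1OC(=C)[C@@H](CCC3(C)OCCO3)[C@]2(C)CCCC(C)(C)[C@H]12 | intermediate
15 | ring-opened C6 aldehyde with C8 ketone and C7–Hg(OCOCF3) | FC(F)(F)C(=O)O[Hg]CC(=O)[C@@H](CCC3(C)OCCO3)[C@]2(C)CCCC(C)(C)[C@@H]2C=O | intermediate (not isolated)
16 | (1S,4S,4aS,8aR)-4-hydroxy-5,5,8a-trimethyl-1-[2-(2-methyl-1,3-dioxolan-2-yl)ethyl]octahydronaphthalen-2(1H)-one | O[C@H]1CC(=O)[C@@H](CCC3(C)OCCO3)[C@]2(C)CCCC(C)(C)[C@H]12 | intermediate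
17 | (1S,2S,4S,4aS,8aR)-2,5,5,8a-tetramethyl-1-[2-(2-methyl-1,3-dioxolan-2-yl)ethyl]decahydronaphthalene-2,4-diol | O[C@H]1C[C@](C)(O)[C@@H](CCC3(C)OCCO3)[C@]2(C)CCCC(C)(C)[C@H]12 | intermediate
18 | (1S,2S,4S,4aS,8aR)-2-hydroxy-2,5,5,8a-tetramethyl-1-[2-(2-methyl-1,3-dioxolan-2-yl)ethyl]decahydronaphthalen-4-yl acetate (descriptors as in 17) | CC(=O)O[C@H]1C[C@](C)(O)[C@@H](CCC3(C)OCCO3)[C@]2(C)CCCC(C)(C)[C@H]12 | intermediate
19 | 4-[(1S,2S,4S,4aS,8aR)-4-acetoxy-2-hydroxy-2,5,5,8a-tetramethyldecahydronaphthalen-1-yl]butan-2-one | CC(=O)O[C@H]1C[C@](C)(O)[C@@H](CCC(C)=O)[C@]2(C)CCCC(C)(C)[C@H]12 | intermediate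
20 | allyl diethylphosphonoacetate [prop-2-en-1-yl 2-(diethoxyphosphoryl)acetate] | C=CCOC(=O)CP(=O)(OCC)OCC | starting material
21 | allyl (2E)-5-[(1S,2S,4S,4aS,8aR)-4-acetoxy-2-hydroxy-2,5,5,8a-tetramethyldecahydronaphthalen-1-yl]-3-methylpent-2-enoate | CC(=O)O[C@H]1C[C@](C)(O)[C@@H](CC/C(C)=C/C(=O)OCC=C)[C@]2(C)CCCC(C)(C)[C@H]12 | intermediate
22 | CNP0221670.1, (2E)-5-[(1S,2S,4S,4aS,8aR)-4-acetoxy-2-hydroxy-2,5,5,8a-tetramethyldecahydronaphthalen-1-yl]-3-methylpent-2-enoic acid | CC(=O)O[C@H]1C[C@](C)(O)[C@@H](CC/C(C)=C/C(=O)O)[C@]2(C)CCCC(C)(C)[C@H]12 | target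

Total steps: 15. Longest linear sequence: 14 (steps 1 and 3–15; step 2 is the side branch).

Steps most likely to fail

Step 10. The organomercurial may persist without cyclising, or the acid released may hydrolyse the dioxolane or dehydrate the aldol. The fallback sets out from 14 and comes back at 16. N-Bromosuccinimide in wet THF with NaHCO3 at 0 °C brominates the enol ether, water adds at C8, and the hemiketal collapses with loss of methanol to the α-bromo keto aldehyde F1. SmI2 (2.2 equiv) in THF at −78 °C then reduces the C7–Br bond to the samarium enolate, which closes ring B in an intramolecular Reformatsky-type aldol through the same chair and gives 16.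

Step 7. The cationic C5 may be trapped from the front by the ester carbonyl (hydroxy lactone) or lose a proton, and part of the hydride may enter from the open face, which erodes the cis relationship. The fallback sets out from 10 and comes back at 14, bypassing 11–13. i-Bu2AlH in toluene at −78 °C reduces the benzyl ester to the epoxy aldehyde F2. Ohira–Bestmann homologation (dimethyl (1-diazo-2-oxopropyl)phosphonate, K2CO3, MeOH) gives the epoxy alkyne F3. The same BF3-induced hydride shift, now without a neighbouring carbonyl, gives the alkynyl aldehyde F4. Palladium diacetate (5 mol%) with methanol in CH2Cl2 then adds the hemiacetal oxygen to the alkyne (6-exo-dig) and gives 14 directly.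

Step 4. The boron bromide may attack the dioxolane, the hindered [3,3] shift may need temperatures at which enantioselectivity erodes, or the enolate geometry may leak. The fallback sets out from 6 and comes back at 8. LiN(i-Pr)2 in THF/DMPU at −78 °C followed by Me3SiCl gives the silyl ketene acetal F5 with the same geometry (C11 cis to O–Si). It rearranges on warming to the racemic acid, that is 8 together with its enantiomer F6. Crystallisation of the 1-phenylethylammonium salt F7 of 8 and acidification return 8; the amine enantiomer is chosen so that the salt of 8 is the less soluble one.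

Further compounds

F1 | step 10 | α-bromo keto aldehyde (C7 bromide of the ring-opened C6 aldehyde / C8 ketone) | BrCC(=O)[C@@H](CCC3(C)OCCO3)[C@]2(C)CCCC(C)(C)[C@@H]2C=O
F2 | step 7 | epoxy aldehyde (C8 aldehyde, spiro-epoxide at C5/C6) | O=C[C@@H](CCC4(C)OCCO4)[C@]2(C)CCCC(C)(C)[C@]23OC3
F3 | step 7 | epoxy alkyne (C8≡C7 terminal alkyne, spiro-epoxide at C5/C6) | C#C[C@@H](CCC4(C)OCCO4)[C@]2(C)CCCC(C)(C)[C@]23OC3
F4 | step 7 | alkynyl aldehyde (C8≡C7 alkyne, C6 aldehyde cis to C9) | C#C[C@@H](CCC3(C)OCCO3)[C@]2(C)CCCC(C)(C)[C@@H]2C=O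
F5 | step 4 | trimethylsilyl ketene acetal of 6 (C11 cis to O–Si) | CC1=C(CO/C(O[Si](C)(C)C)=C/CCC2(C)OCCO2)C(C)(C)CCC1
F6 | step 4 | enantiomer of 8, (2R)-4-(2-methyl-1,3-dioxolan-2-yl)-2-[(1R)-1,3,3-trimethyl-2-methylidenecyclohexyl]butanoic acid | OC(=O)[C@H](CCC1(C)OCCO1)[C@@]2(C)CCCC(C)(C)C2=C
F7 | step 4 | 1-phenylethylammonium salt of 8 (the structure does not show the hand of the amine) | OC(=O)[C@@H](CCC1(C)OCCO1)[C@]2(C)CCCC(C)(C)C2=C.CC(N)c1ccccc1
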